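**Retrosynthetic overview**

1. Baeomycesic acid is a depside. The aryl ester between the ring A carboxyl and the 4-oxygen of ring B is cut first, giving 3-formyl-2-hydroxy-4-methoxy-6-methylbenzoic acid and benzyl 2,4-dihydroxy-3,6-dimethylbenzoate. Ring B is bought intact as its methyl ester and only re-esterified.
2. The strategy rests on ring A: C1 (carboxyl), C2 (free OH), C3 (CHO), C4 (OMe), C5 (H), C6 (CH3). It is a resorcinol whose two oxygens are already differentiated and flank the formyl carbon, which is the pattern a vinylketene/1-methoxyalkyne benzannulation delivers. C2 and its OH come from the ketene carbonyl, C3 (as CH2OSi) and C4–OMe from the alkyne, and C5, C6 and C1 with its ester from an alkenyl diazo ketone.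
3. Ring A is the only ring constructed (bonds C2–C3 and C4–C5, then C1–C2). Its precursors are a diazo enone (two steps from butane-2,3-dione) and a silyloxymethyl methoxyalkyne (two steps from chloroacetaldehyde dimethyl acetal).
4. After ring formation: desilylation, benzylic oxidation to the aldehyde, tert-butyl ester cleavage, depside esterification, hydrogenolysis.

Key step: step 5

Remark: the target is achiral, so no stereocenter has to be set; the only stereochemical element handled is the E geometry of the enoate in the diazo ketone, which disappears on aromatization.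

**Route**

Step 1
Reactants: 1 butane-2,3-dione; 2 tert-butyl (triphenylphosphoranylidene)acetate
Product: 3 tert-butyl (2E)-3-methyl-4-oxopent-2-enoate
Conditions: 1 (2 equiv), CH2Cl2, 0 °C to rt
Reagents that add atoms: none
Why: Wittig olefination with a stabilized ylide, which condenses once with the activated 1,2-dione (used in excess, the remaining ketone of 3 being conjugated and hindered) and gives the thermodynamically preferred E alkene with the ester trans to the acetyl group.

Step 2
Reactants: 3 tert-butyl (2E)-3-methyl-4-oxopent-2-enoate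
Product: 5 tert-butyl (2E)-5-diazo-3-methyl-4-oxopent-2-enoate, via trifluoroacetyl ketone 4 (not isolated)
Conditions: LiN(SiMe3)2, THF, −78 °C; CF3CO2CH2CF3, −78 °C; aq. HCl work-up; then MsN3, Et3N, H2O (1 equiv), MeCN, rt
Reagents that add atoms: methanesulfonyl azide, CS(=O)(=O)N=[N+]=[N-] (the two diazo nitrogens); 2,2,2-trifluoroethyl trifluoroacetate, O=C(OCC(F)(F)F)C(F)(F)F (trifluoroacetyl group of intermediate 4 only)
Why: Detrifluoroacetylative diazo transfer (Regitz-type transfer to a trifluoroacetyl-activated ketone, the Danheiser protocol for enone methyl ketones), in which the ketone can enolize only at the acetyl methyl group, Claisen acylation gives 4, and sulfonyl azide transfer with loss of the trifluoroacetyl group to the sulfonamide nitrogen leaves the alkene geometry untouched.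

Step 3
Reactants: 6 chloroacetaldehyde dimethyl acetal (2-chloro-1,1-dimethoxyethane)
Product: 8 3-methoxyprop-2-yn-1-ol, via lithium methoxyacetylide 7 (not isolated)
Conditions: LiNEt2 (3.1 equiv, from Et2NH and n-BuLi), THF, 0 °C; then (CH2O)n, −78 °C to rt; H2O quench
Reagents that add atoms: formaldehyde (as paraformaldehyde), C=O; lithium diethylamide, [Li+].CC[N-]CC (lithium of intermediate 7 only)
Why: Twofold base-induced elimination (methanol, then HCl) followed by deprotonation gives the lithium alkoxyacetylide in one pot, its 1,2-addition to formaldehyde is a standard acetylide hydroxymethylation, and the basic aqueous quench protects the acid-sensitive ynol ether.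

Step 4
Reactants: 8 3-methoxyprop-2-yn-1-ol
Product: 9 tert-butyl[(3-methoxyprop-2-yn-1-yl)oxy]dimethylsilane
Conditions: TBSCl, imidazole, CH2Cl2, 0 °C to rt (crude 8 used directly)
Reagents that add atoms: tert-butyldimethylsilyl chloride, CC(C)(C)[Si](C)(C)Cl
Why: Imidazole-promoted O-silylation of a primary alcohol in a buffered, non-acidic medium that leaves the ynol ether intact, the silyl ether removing the free hydroxyl that would otherwise trap the ketene in step 5.

Step 5
Reactants: 5 tert-butyl (2E)-5-diazo-3-methyl-4-oxopent-2-enoate; 9 tert-butyl[(3-methoxyprop-2-yn-1-yl)oxy]dimethylsilane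
Product: 13 tert-butyl 3-({[tert-butyl(dimethyl)silyl]oxy}methyl)-2-hydroxy-4-methoxy-6-methylbenzoate, via vinylketene 10 (not isolated), via vinylcyclobutenone 11 (not isolated), via dienylketene 12 (not isolated)
Conditions: 9 (1.5 equiv), hν (medium-pressure Hg lamp, Vycor filter), degassed ClCH2CH2Cl, rt; then 80 °C
Reagents that add atoms: none
Why: Photolysis of 5 expels N2 and the alkenyl group migrates (photochemical Wolff rearrangement) to give vinylketene 10, whose ketene C=C adds to the electron-rich alkyne of 9 in a [2+2] cycloaddition (bonds C2–C3 and C4–C5) to give 4-alkenylcyclobutenone 11. Four-electron electrocyclic opening of 11 (photochemical at rt, thermal on heating) gives dienylketene 12, and ring A is closed by a thermal six-electron electrocyclization between the ketene carbon and the ester-bearing alkene terminus (bond C1–C2), after which the cyclohexadienone, a β-keto ester, tautomerizes to the hydrogen-bonded salicylate. The closest known reaction type is the Danheiser benzannulation in its diazo ketone variant with alkoxy- and siloxyalkynes. No stereocenter is present in 13; the sp3 centre of 11 is racemic and is lost on ring opening. The selectivity needed is the regiochemistry of the [2+2] step, and it is secured by the polarization of the ynol ether, whose carbon remote from oxygen is nucleophilic and bonds to the electrophilic ketene carbonyl carbon, placing CH2OTBS between the new OH and the OMe. The E enoate keeps the ester on the outside of the closing triene, and the excess of 9 intercepts the ketene before it can acylate the product phenol.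

Step 6
Reactants: 13 tert-butyl 3-({[tert-butyl(dimethyl)silyl]oxy}methyl)-2-hydroxy-4-methoxy-6-methylbenzoate
Product: 14 tert-butyl 2-hydroxy-3-(hydroxymethyl)-4-methoxy-6-methylbenzoate
Conditions: Bu4NF, AcOH, THF, 0 °C to rt
Reagents that add atoms: none
Why: Fluoride-induced desilylation of the primary silyl ether, buffered with acetic acid so that the phenoxide of the hydroxybenzyl alcohol is not generated, with the tert-butyl ester and the aryl methyl ether inert.

Step 7
Reactants: 14 tert-butyl 2-hydroxy-3-(hydroxymethyl)-4-methoxy-6-methylbenzoate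
Product: 15 tert-butyl 3-formyl-2-hydroxy-4-methoxy-6-methylbenzoate
Conditions: activated MnO2 (excess), CH2Cl2, rt
Reagents that add atoms: none
Why: MnO2 oxidation, selective for benzylic alcohols and established for 2-hydroxybenzyl alcohols, stops at the aldehyde, which is stabilized by its hydrogen bond to the C2 hydroxyl.

Step 8
Reactants: 15 tert-butyl 3-formyl-2-hydroxy-4-methoxy-6-methylbenzoate
Product: 16 3-formyl-2-hydroxy-4-methoxy-6-methylbenzoic acid
Conditions: CF3CO2H/CH2Cl2 (1:3), 0 °C to rt
Reagents that add atoms: none
Why: Acidolysis of the tert-butyl ester by alkyl–oxygen cleavage (tert-butyl cation lost as isobutene), which the aldehyde, methyl ether and phenol tolerate, the formyl group deactivating the ring towards protodecarboxylation and tert-butylation.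

Step 9
Reactants: 17 methyl 2,4-dihydroxy-3,6-dimethylbenzoate
Product: 18 2,4-dihydroxy-3,6-dimethylbenzoic acid
Conditions: conc. H2SO4, 0 °C to rt; then ice water
Reagents that add atoms: water, O
Why: AAc1 ester hydrolysis, in which the di-ortho-substituted electron-rich benzoate ionizes to the acylium ion in concentrated H2SO4 and is captured by water on quenching, bypassing the steric and electronic shielding that blocks saponification and staying cold enough to avoid decarboxylation.

Step 10
Reactants: 18 2,4-dihydroxy-3,6-dimethylbenzoic acid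
Product: 19 benzyl 2,4-dihydroxy-3,6-dimethylbenzoate
Conditions: BnBr, KHCO3, DMF, rt
Reagents that add atoms: benzyl bromide, BrCc1ccccc1
Why: SN2 O-alkylation of the carboxylate, KHCO3 ionizing only the carboxylic acid so that the phenols are not benzylated.

Step 11
Reactants: 16 3-formyl-2-hydroxy-4-methoxy-6-methylbenzoic acid; 19 benzyl 2,4-dihydroxy-3,6-dimethylbenzoate
Product: 21 benzyl 4-[(3-formyl-2-hydroxy-4-methoxy-6-methylbenzoyl)oxy]-2-hydroxy-3,6-dimethylbenzoate, via acyl trifluoroacetate 20 (not isolated)
Conditions: (CF3CO)2O, toluene, rt; aq. NaHCO3 work-up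
Reagents that add atoms: trifluoroacetic anhydride, O=C(OC(=O)C(F)(F)F)C(F)(F)F (trifluoroacetyl group of intermediate 20 only)
Why: Mixed-anhydride esterification (the trifluoroacetic anhydride method used for depsides), in which 16 is activated as 20 and acylates the free, unhindered 4-hydroxyl of 19, while the 2-hydroxyls of both partners are held in hydrogen bonds to their ortho carbonyl groups and any trifluoroacetate formed on them is lost on aqueous work-up.

Step 12
Reactants: 21 benzyl 4-[(3-formyl-2-hydroxy-4-methoxy-6-methylbenzoyl)oxy]-2-hydroxy-3,6-dimethylbenzoate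
Product: 22 baeomycesic acid, 4-[(3-formyl-2-hydroxy-4-methoxy-6-methylbenzoyl)oxy]-2-hydroxy-3,6-dimethylbenzoic acid
Conditions: H2 (1 atm), 10% Pd/C, EtOAc, rt
Reagents that add atoms: none
Why: Hydrogenolysis of the benzyl ester over palladium, the benzylic C–O bond being cleaved under one atmosphere much faster than the hydrogen-bonded aryl aldehyde is reduced, and the depside aryl ester not being benzylic.

**Compound list**

1 | butane-2,3-dione | CC(=O)C(C)=O | starting material
2 | tert-butyl (triphenylphosphoranylidene)acetate | CC(C)(C)OC(=O)C=P(c1ccccc1)(c1ccccc1)c1ccccc1 | starting material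
3 | tert-butyl (2E)-3-methyl-4-oxopent-2-enoate | CC(C)(C)OC(=O)/C=C(\C)C(C)=O | intermediate
4 | tert-butyl (2E)-7,7,7-trifluoro-3-methyl-4,6-dioxohept-2-enoate | CC(C)(C)OC(=O)/C=C(\C)C(=O)CC(=O)C(F)(F)F | intermediate
5 | tert-butyl (2E)-5-diazo-3-methyl-4-oxopent-2-enoate | CC(C)(C)OC(=O)/C=C(\C)C(=O)C=[N+]=[N-] | intermediate
6 | chloroacetaldehyde dimethyl acetal (2-chloro-1,1-dimethoxyethane) | COC(CCl)OC | starting material
7 | lithium methoxyacetylide | [Li]C#COC | intermediate
8 | 3-methoxyprop-2-yn-1-ol | COC#CCO | intermediate
9 | tert-butyl[(3-methoxyprop-2-yn-1-yl)oxy]dimethylsilane | COC#CCO[Si](C)(C)C(C)(C)C | intermediate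
10 | tert-butyl (2E)-3-methyl-5-oxopenta-2,4-dienoate (vinylketene) | CC(C)(C)OC(=O)/C=C(\C)C=C=O | intermediate
11 | tert-butyl (2E)-3-[3-({[tert-butyl(dimethyl)silyl]oxy}methyl)-2-methoxy-4-oxocyclobut-2-en-1-yl]but-2-enoate (racemic) | COC1=C(CO[Si](C)(C)C(C)(C)C)C(=O)C1/C(C)=C/C(=O)OC(C)(C)C | intermediate
12 | tert-butyl (2E,4E)-6-({[tert-butyl(dimethyl)silyl]oxy}methyl)-5-methoxy-3-methyl-7-oxohepta-2,4,6-trienoate (dienylketene, C3 and C6 cis across C4=C5) | CC(C)(C)OC(=O)/C=C(\C)/C=C(/OC)\C(CO[Si](C)(C)C(C)(C)C)=C=O | intermediate
13 | tert-butyl 3-({[tert-butyl(dimethyl)silyl]oxy}methyl)-2-hydroxy-4-methoxy-6-methylbenzoate | COc1cc(C)c(C(=O)OC(C)(C)C)c(O)c1CO[Si](C)(C)C(C)(C)C | intermediate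
14 | tert-butyl 2-hydroxy-3-(hydroxymethyl)-4-methoxy-6-methylbenzoate | COc1cc(C)c(C(=O)OC(C)(C)C)c(O)c1CO | intermediate
15 | tert-butyl 3-formyl-2-hydroxy-4-methoxy-6-methylbenzoate | COc1cc(C)c(C(=O)OC(C)(C)C)c(O)c1C=O | intermediate
16 | 3-formyl-2-hydroxy-4-methoxy-6-methylbenzoic acid | COc1cc(C)c(C(=O)O)c(O)c1C=O | intermediate
17 | methyl 2,4-dihydroxy-3,6-dimethylbenzoate | COC(=O)c1c(C)cc(O)c(C)c1O | starting material
18 | 2,4-dihydroxy-3,6-dimethylbenzoic acid | OC(=O)c1c(C)cc(O)c(C)c1O | intermediate
19 | benzyl 2,4-dihydroxy-3,6-dimethylbenzoate | O=C(OCc1ccccc1)c1c(C)cc(O)c(C)c1O | intermediate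
20 | 3-formyl-2-hydroxy-4-methoxy-6-methylbenzoic trifluoroacetic anhydride | COc1cc(C)c(C(=O)OC(=O)C(F)(F)F)c(O)c1C=O | intermediate
21 | benzyl 4-[(3-formyl-2-hydroxy-4-methoxy-6-methylbenzoyl)oxy]-2-hydroxy-3,6-dimethylbenzoate | COc1cc(C)c(C(=O)Oc2cc(C)c(C(=O)OCc3ccccc3)c(O)c2C)c(O)c1C=O | intermediate
22 | baeomycesic acid | COc1cc(C)c(C(=O)Oc2cc(C)c(C(=O)O)c(O)c2C)c(O)c1C=O | target

**Step count**

Total: 12 steps. Longest linear sequence: 8 steps (steps 1, 2, 5, 6, 7, 8, 11, 12; the alkyne branch through steps 3 and 4 is equally long).

**Steps most likely to fail**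

Step 5 (benzannulation). Under irradiation the enoate double bond can isomerize, and the diazo group can add as a dipole to the electron-poor alkene of a second molecule, so that less ketene is formed. The ester-substituted vinylketene may also be consumed by dimerization or by acylation of the product phenol faster than it adds to the alkyne, or the cascade may stall at the cyclobutenone.

Fallback: it sets out from 9 and comes back to the route at 16. The carboxyl carbon is taken off the ketene partner and introduced after the ring is made. 1-Diazo-3-methylbut-3-en-2-one F1 would be prepared from commercial 3-methylbut-3-en-2-one by the diazo transfer sequence of step 2. Irradiation of F1 with 9 under the conditions of step 5 (a benzannulation with a simple alkyl-substituted vinylketene) should give 2-({[tert-butyl(dimethyl)silyl]oxy}methyl)-3-methoxy-5-methylphenol F2. Its only free ortho position would be formylated (MgCl2, Et3N, (CH2O)n, MeCN, reflux; magnesium-mediated ortho-formylation) to 3-({[tert-butyl(dimethyl)silyl]oxy}methyl)-2-hydroxy-4-methoxy-6-methylbenzaldehyde F3. Pinnick oxidation (NaClO2, NaH2PO4, 2-methylbut-2-ene, t-BuOH/H2O) would give 3-({[tert-butyl(dimethyl)silyl]oxy}methyl)-2-hydroxy-4-methoxy-6-methylbenzoic acid F4. Desilylation (Bu4NF, AcOH, THF) would give 2-hydroxy-3-(hydroxymethyl)-4-methoxy-6-methylbenzoic acid F5, and MnO2 oxidation of the benzylic alcohol would give 16, so that steps 6 to 8 fall away.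

Step 2 (diazo transfer). The lithium enolate can add in conjugate fashion to the strongly electrophilic ene-keto ester before it is trifluoroacetylated, the vinylogous methyl group can be deprotonated in competition, and the diazo ketone can be lost by intermolecular dipolar cycloaddition on concentration.

Fallback: it sets out from 3 and comes back at 5, and it avoids the lithium enolate. Soft enolization of 3 (Me3SiOTf, Et3N, CH2Cl2, 0 °C) would give tert-butyl (2E)-3-methyl-4-[(trimethylsilyl)oxy]penta-2,4-dienoate F6. Bromination with NBS (THF, 0 °C) would give tert-butyl (2E)-5-bromo-3-methyl-4-oxopent-2-enoate F7. Treatment of F7 with N,N'-ditosylhydrazine and DBU (THF, 0 °C) would build the diazo group by N-alkylation and twofold loss of sulfinate, giving 5.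

Step 3 (methoxyalkyne). The elimination may be incomplete, the alkoxyacetylide may decompose before it is trapped, capture by paraformaldehyde may be slow in the presence of diethylamine, and the volatile, acid-sensitive alcohol may be lost by evaporation or hydration during isolation.

Fallback: it sets out from 5 and comes back at 13, replacing the methoxyalkyne by a siloxyalkyne and introducing the methyl group afterwards. Commercial tert-butyldimethyl(prop-2-yn-1-yloxy)silane would be lithiated (n-BuLi, THF, −78 °C), oxidized to the ynolate with t-BuOOLi and O-silylated with i-Pr3SiOTf to give tert-butyl(dimethyl)[(3-{[tri(propan-2-yl)silyl]oxy}prop-2-yn-1-yl)oxy]silane F8. Benzannulation of 5 with F8 under the conditions of step 5, with the same regiochemical polarization, should give tert-butyl 3-({[tert-butyl(dimethyl)silyl]oxy}methyl)-2-hydroxy-6-methyl-4-{[tri(propan-2-yl)silyl]oxy}benzoate F9. Fluoride-triggered cleavage of the aryl silyl ether with methylation of the liberated phenoxide in the same flask (CsF, MeI, DMF, 0 °C to rt) should give 13; the hydrogen-bonded C2 hydroxyl is expected to stay unmethylated and the alkyl silyl ether is expected to react more slowly than the aryl one.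

**Further compounds**

F1 | step 5 | 1-diazo-3-methylbut-3-en-2-one | C=C(C)C(=O)C=[N+]=[N-]
F2 | step 5 | 2-({[tert-butyl(dimethyl)silyl]oxy}methyl)-3-methoxy-5-methylphenol | COc1cc(C)cc(O)c1CO[Si](C)(C)C(C)(C)C
F3 | step 5 | 3-({[tert-butyl(dimethyl)silyl]oxy}methyl)-2-hydroxy-4-methoxy-6-methylbenzaldehyde | COc1cc(C)c(C=O)c(O)c1CO[Si](C)(C)C(C)(C)C
F4 | step 5 | 3-({[tert-butyl(dimethyl)silyl]oxy}methyl)-2-hydroxy-4-methoxy-6-methylbenzoic acid | COc1cc(C)c(C(=O)O)c(O)c1CO[Si](C)(C)C(C)(C)C
F5 | step 5 | 2-hydroxy-3-(hydroxymethyl)-4-methoxy-6-methylbenzoic acid | COc1cc(C)c(C(=O)O)c(O)c1CO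
F6 | step 2 | tert-butyl (2E)-3-methyl-4-[(trimethylsilyl)oxy]penta-2,4-dienoate | C=C(O[Si](C)(C)C)/C(C)=C/C(=O)OC(C)(C)C
F7 | step 2 | tert-butyl (2E)-5-bromo-3-methyl-4-oxopent-2-enoate | BrCC(=O)/C(C)=C/C(=O)OC(C)(C)C
F8 | step 3 | tert-butyl(dimethyl)[(3-{[tri(propan-2-yl)silyl]oxy}prop-2-yn-1-yl)oxy]silane | CC(C)[Si](OC#CCO[Si](C)(C)C(C)(C)C)(C(C)C)C(C)C
F9 | step 3 | tert-butyl 3-({[tert-butyl(dimethyl)silyl]oxy}methyl)-2-hydroxy-6-methyl-4-{[tri(propan-2-yl)silyl]oxy}benzoate | Cc1cc(O[Si](C(C)C)(C(C)C)C(C)C)c(CO[Si](C)(C)C(C)(C)C)c(O)c1C(=O)OC(C)(C)C
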